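**Retrosynthetic overview**

1. Target 25 ⇐ MOM removal and C8 acylation (directed metalation of the only ring C–H, Weinreb amide 21) of (S)-chromanol 20 ⇐ Corey–Bakshi–Shibata reduction of 2,2-dimethylchroman-3-one 19, which sets C3.
2. 19 ⇐ open-chain aldehyde / N-acyloxyphthalimide 17: a carbene-catalysed decarboxylative radical acylation forms C2–C3 and thereby closes the pyran ring, the only ring made in the route (ring A and the phenyl ring are bought).
3. Enabling feature: C2 is a fully substituted carbon carrying the ring oxygen O1 and two methyl groups, bonded directly to the oxygenated carbon C3. C2 can therefore be generated as a stabilised tertiary alpha-aryloxy radical from ArO–CMe2–CO2H (the extra carboxyl carbon leaves as CO2) and C3 as the acyl carbon of an aldehyde, while O1 on C8a and C4 on C4a, ortho on ring A, hold the two carbons 1,6.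
4. 17 ⇐ phenol 10 (O-alkylation with 2-bromoisobutyric acid, active ester, allyl cleavage) ⇐ Claisen rearrangement of allyl ether 9 ⇐ phenol 7 ⇐ iridium-catalysed C–H borylation/oxidation of bis-MOM 2-methylresorcinol 3. In 7 the hydroxyl para to the methyl is the unique future O1 and its two ortho carbons are equivalent, so no regiochemical choice arises.

Key step: step 8

Remark: chroman numbering is used throughout (O1, C2, C3, C4, C4a, C5–C8, C8a); the stereocentre of the target is C3 with the (S) configuration. Amide 21 and the thiazolium salt of step 8 are taken as purchasable.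

**Step 1**
Reactants: 1 2-methylresorcinol (2-methylbenzene-1,3-diol); 2 chloromethyl methyl ether
Product: 3 1,3-bis(methoxymethoxy)-2-methylbenzene
Conditions: NaH (2.4 equiv), 2 (2.4 equiv), DMF, 0 °C to rt
Reagents that add atoms: chloromethyl methyl ether 2, COCCl
Why: Williamson etherification of both phenoxides should give the bis-MOM ether, which is base-stable, later directs the metalation at C8 and is removed by mild acid.

**Step 2**
Reactants: 3 1,3-bis(methoxymethoxy)-2-methylbenzene; 4 bis(pinacolato)diboron; 5 hydrogen peroxide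
Product: 7 3,5-bis(methoxymethoxy)-4-methylphenol, via aryl pinacol boronate 6 (not isolated)
Conditions: [Ir(OMe)(cod)]2 (1.5 mol %), 4,4'-di-tert-butyl-2,2'-bipyridine (3 mol %), 4 (1.0 equiv), THF, 80 °C; then 30 % aq. H2O2, NaOH, 0 °C
Reagents that add atoms: hydrogen peroxide 5, OO
Why: Sterically controlled iridium-catalysed C–H borylation of a 1,2,3-trisubstituted arene should go to the one C–H without an ortho substituent (para to the methyl), and oxidation of the C–B bond at that position gives the phenol.

**Step 3**
Reactants: 7 3,5-bis(methoxymethoxy)-4-methylphenol; 8 allyl bromide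
Product: 9 1,3-bis(methoxymethoxy)-2-methyl-5-(prop-2-en-1-yloxy)benzene
Conditions: K2CO3 (1.5 equiv), 8 (1.3 equiv), acetone, reflux
Reagents that add atoms: allyl bromide 8, C=CCBr
Why: Williamson O-allylation of the only free phenol should proceed cleanly under carbonate conditions that leave the MOM ethers untouched.

**Step 4**
Reactants: 9 1,3-bis(methoxymethoxy)-2-methyl-5-(prop-2-en-1-yloxy)benzene
Product: 10 3,5-bis(methoxymethoxy)-4-methyl-2-(prop-2-en-1-yl)phenol
Conditions: N,N-diethylaniline, 190 °C
Reagents that add atoms: none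
Why: Aromatic Claisen rearrangement ([3,3]-sigmatropic shift, then tautomerisation) should deliver the allyl group to one of the two equivalent ortho carbons, placing the future C4–C3 chain next to the future O1; the para position is blocked by the methyl group.

**Step 5**
Reactants: 10 3,5-bis(methoxymethoxy)-4-methyl-2-(prop-2-en-1-yl)phenol; 11 2-bromo-2-methylpropanoic acid
Product: 12 2-[3,5-bis(methoxymethoxy)-4-methyl-2-(prop-2-en-1-yl)phenoxy]-2-methylpropanoic acid
Conditions: powdered NaOH (6 equiv), 11 (2.5 equiv), 2-butanone, 50 °C; then 1 M HCl to pH 3, 0 °C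
Reagents that add atoms: 2-bromo-2-methylpropanoic acid 11, CC(C)(Br)C(=O)O
Why: Williamson-type O-alkylation of the sodium phenoxide at the tertiary carbon of the bromo acid carboxylate is the standard entry to 2-aryloxy-2-methylpropanoic acids and installs O1–C2 with both methyl groups and the carboxyl group that is lost in step 8.

**Step 6**
Reactants: 12 2-[3,5-bis(methoxymethoxy)-4-methyl-2-(prop-2-en-1-yl)phenoxy]-2-methylpropanoic acid; 13 N-hydroxyphthalimide
Product: 14 1,3-dioxoisoindolin-2-yl 2-[3,5-bis(methoxymethoxy)-4-methyl-2-(prop-2-en-1-yl)phenoxy]-2-methylpropanoate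
Conditions: 13 (1.1 equiv), N,N'-diisopropylcarbodiimide (1.2 equiv), DMAP (10 mol %), CH2Cl2, rt
Reagents that add atoms: N-hydroxyphthalimide 13, ON1C(=O)c2ccccc2C1=O
Why: Steglich-type carbodiimide esterification should convert the hindered acid into the redox-active N-acyloxyphthalimide under neutral conditions that spare the MOM ethers and the alkene.

**Step 7**
Reactants: 14 1,3-dioxoisoindolin-2-yl 2-[3,5-bis(methoxymethoxy)-4-methyl-2-(prop-2-en-1-yl)phenoxy]-2-methylpropanoate; 15 sodium periodate
Product: 17 1,3-dioxoisoindolin-2-yl 2-[3,5-bis(methoxymethoxy)-4-methyl-2-(2-oxoethyl)phenoxy]-2-methylpropanoate, via vicinal diol 16 (not isolated)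
Conditions: K2OsO4·2H2O (2 mol %), 15 (3 equiv), 2,6-lutidine (2 equiv), 1,4-dioxane/H2O 3:1, rt
Reagents that add atoms: sodium periodate 15, [Na+].[O-]I(=O)(=O)=O
Why: Lemieux–Johnson oxidation (catalytic dihydroxylation, then periodate cleavage of the diol) should shorten the allyl group to the arylacetaldehyde, the lutidine buffer protecting the MOM ethers and limiting hydrolysis of the hindered active ester.

**Step 8**
Reactants: 17 1,3-dioxoisoindolin-2-yl 2-[3,5-bis(methoxymethoxy)-4-methyl-2-(2-oxoethyl)phenoxy]-2-methylpropanoate
Product: 19 5,7-bis(methoxymethoxy)-2,2,6-trimethyl-2H-chromen-3(4H)-one, via Breslow intermediate 18 (not isolated)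
Conditions: 3-(2,6-diisopropylphenyl)-5,6,7,8-tetrahydro-4H-cyclohepta[d]thiazol-3-ium perchlorate (10 mol %), Cs2CO3 (20 mol %), degassed DMSO (0.02 M), 60 °C, argon
Reagents that add atoms: none
Why: Proposed new method: the carbene adds to the aldehyde of 17 to give Breslow intermediate 18, whose enolate passes one electron to the N-acyloxyphthalimide, so that loss of phthalimide anion and CO2 leaves a carbene-bound ketyl radical at C3 and a tertiary alpha-aryloxy radical at C2 in the same molecule; their combination makes the C2–C3 bond and expulsion of the carbene from the resulting alkoxide gives ketone 19. The closest known reaction type is the intermolecular carbene-catalysed decarboxylative radical acylation of tertiary alkyl N-acyloxyphthalimides with aliphatic aldehydes to hindered dialkyl ketones; new here are only the ring-closing mode and the alpha-aryloxy substituent on the radical. The pyranone ring (O1, C2, C3, C4, C4a, C8a) closes by combination of a 1,6-radical pair, a closure without a Baldwin constraint because no multiple bond is attacked. No stereocentre is formed: C2 carries two methyl groups and C3 leaves the step as a carbonyl carbon, whose configuration is set in step 9. The step needs C–C combination to win over hydrogen transfer inside the radical pair, over two-electron acyl transfer from the active ester to the aldehyde enolate and over intermolecular coupling. The persistence of the carbene-stabilised ketyl, the 1,6 relation fixed by the ortho O1 and C4 arms on ring A, the neopentyl-like shielding of the ester carbonyl by the C2 methyl groups, the merely catalytic amount of base and high dilution should secure this.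

**Step 9**
Reactants: 19 5,7-bis(methoxymethoxy)-2,2,6-trimethyl-2H-chromen-3(4H)-one
Product: 20 (3S)-5,7-bis(methoxymethoxy)-2,2,6-trimethyl-3,4-dihydro-2H-chromen-3-ol
Conditions: (R)-2-methyl-CBS-oxazaborolidine (15 mol %), BH3·SMe2 (0.8 equiv), THF, −20 °C; MeOH quench, aqueous work-up
Reagents that add atoms: none
Why: Corey–Bakshi–Shibata reduction: the ketone should bind the catalyst–borane complex with its large flank (quaternary C2) turned away and its small flank (C4 methylene) toward the catalyst, so that hydride is delivered to the Re face of C3 and the (S)-carbinol results.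

**Step 10**
Reactants: 20 (3S)-5,7-bis(methoxymethoxy)-2,2,6-trimethyl-3,4-dihydro-2H-chromen-3-ol; 21 N-methoxy-N-methyl-3-phenylpropanamide
Product: 24 1-[(3S)-3-hydroxy-5,7-bis(methoxymethoxy)-2,2,6-trimethyl-3,4-dihydro-2H-chromen-8-yl]-3-phenylpropan-1-one, via C8-lithio lithium alkoxide 22 (not isolated), via tetrahedral lithium adduct 23 (not isolated)
Conditions: n-BuLi (2.3 equiv), THF, −20 to 0 °C; then 21 (1.3 equiv), −78 to 0 °C; aq. NH4Cl
Reagents that add atoms: N-methoxy-N-methyl-3-phenylpropanamide 21, CON(C)C(=O)CCc1ccccc1
Why: Directed ortho-metalation followed by Weinreb ketone synthesis: after the first equivalent of base has formed the C3 alkoxide, C8–H (the only ring hydrogen, flanked by the C7 MOM ether and O1) should be removed, and the aryllithium adds only once because chelated adduct 23 persists until the quench; C3 is not touched.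

**Step 11**
Reactants: 24 1-[(3S)-3-hydroxy-5,7-bis(methoxymethoxy)-2,2,6-trimethyl-3,4-dihydro-2H-chromen-8-yl]-3-phenylpropan-1-one
Product: 25 1-[(3S)-3,5,7-trihydroxy-2,2,6-trimethyl-3,4-dihydro-2H-chromen-8-yl]-3-phenylpropan-1-one (the target dihydrochalcone)
Conditions: 3 M aq. HCl, MeOH, 45 °C
Reagents that add atoms: none
Why: Acid-catalysed acetal exchange with methanol should remove both aryl MOM ethers, while the tertiary alkyl aryl ether, the secondary alcohol and the C3 stereocentre (not enolisable, not ionisable under dilute acid) survive, and the fully substituted ring offers no site to the released formaldehyde equivalent.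

**Compound list**

1 | 2-methylresorcinol | Cc1c(O)cccc1O | starting material
2 | chloromethyl methyl ether | COCCl | starting material
3 | 1,3-bis(methoxymethoxy)-2-methylbenzene | Cc1c(OCOC)cccc1OCOC | intermediate
4 | bis(pinacolato)diboron | CC1(C)OB(OC1(C)C)B1OC(C)(C)C(C)(C)O1 | starting material
5 | hydrogen peroxide | OO | starting material
6 | 2-[3,5-bis(methoxymethoxy)-4-methylphenyl]-4,4,5,5-tetramethyl-1,3,2-dioxaborolane (formed in the flask) | Cc1c(OCOC)cc(cc1OCOC)B1OC(C)(C)C(C)(C)O1 | intermediate
7 | 3,5-bis(methoxymethoxy)-4-methylphenol | Cc1c(OCOC)cc(O)cc1OCOC | intermediate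
8 | allyl bromide | C=CCBr | starting material
9 | 1,3-bis(methoxymethoxy)-2-methyl-5-(prop-2-en-1-yloxy)benzene | Cc1c(OCOC)cc(OCC=C)cc1OCOC | intermediate
10 | 3,5-bis(methoxymethoxy)-4-methyl-2-(prop-2-en-1-yl)phenol | Cc1c(OCOC)cc(O)c(CC=C)c1OCOC | intermediate
11 | 2-bromo-2-methylpropanoic acid | CC(C)(Br)C(=O)O | starting material
12 | 2-[3,5-bis(methoxymethoxy)-4-methyl-2-(prop-2-en-1-yl)phenoxy]-2-methylpropanoic acid | Cc1c(OCOC)cc(OC(C)(C)C(=O)O)c(CC=C)c1OCOC | intermediate
13 | N-hydroxyphthalimide | ON1C(=O)c2ccccc2C1=O | starting material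
14 | 1,3-dioxoisoindolin-2-yl 2-[3,5-bis(methoxymethoxy)-4-methyl-2-(prop-2-en-1-yl)phenoxy]-2-methylpropanoate | Cc1c(OCOC)cc(OC(C)(C)C(=O)ON2C(=O)c3ccccc3C2=O)c(CC=C)c1OCOC | intermediate
15 | sodium periodate | [Na+].[O-]I(=O)(=O)=O | starting material
16 | 1,3-dioxoisoindolin-2-yl 2-[2-(2,3-dihydroxypropyl)-3,5-bis(methoxymethoxy)-4-methylphenoxy]-2-methylpropanoate (racemic, formed in the flask) | Cc1c(OCOC)cc(OC(C)(C)C(=O)ON2C(=O)c3ccccc3C2=O)c(CC(O)CO)c1OCOC | intermediate
17 | 1,3-dioxoisoindolin-2-yl 2-[3,5-bis(methoxymethoxy)-4-methyl-2-(2-oxoethyl)phenoxy]-2-methylpropanoate | Cc1c(OCOC)cc(OC(C)(C)C(=O)ON2C(=O)c3ccccc3C2=O)c(CC=O)c1OCOC | intermediate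
18 | Breslow intermediate: enaminol from 17 and the thiazol-2-ylidene (formed in the flask) | OC(Cc1c(OC(C)(C)C(=O)ON2C(=O)c3ccccc3C2=O)cc(OCOC)c(C)c1OCOC)=C1SC2=C(CCCCC2)N1c1c(C(C)C)cccc1C(C)C | intermediate
19 | 5,7-bis(methoxymethoxy)-2,2,6-trimethyl-2H-chromen-3(4H)-one | Cc1c(OCOC)c2c(cc1OCOC)OC(C)(C)C(=O)C2 | intermediate
20 | (3S)-5,7-bis(methoxymethoxy)-2,2,6-trimethyl-3,4-dihydro-2H-chromen-3-ol | Cc1c(OCOC)c2c(cc1OCOC)OC(C)(C)[C@@H](O)C2 | intermediate
21 | N-methoxy-N-methyl-3-phenylpropanamide | CON(C)C(=O)CCc1ccccc1 | starting material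
22 | lithium (3S)-8-lithio-5,7-bis(methoxymethoxy)-2,2,6-trimethyl-3,4-dihydro-2H-chromen-3-olate (formed in the flask) | Cc1c(OCOC)c2c(c([Li])c1OCOC)OC(C)(C)[C@@H](O[Li])C2 | intermediate
23 | dilithium salt of the tetrahedral adduct of 22 and 21 (formed in the flask, mixture at the new carbinol carbon) | Cc1c(OCOC)c2c(c(C(O[Li])(CCc3ccccc3)N(C)OC)c1OCOC)OC(C)(C)[C@@H](O[Li])C2 | intermediate
24 | 1-[(3S)-3-hydroxy-5,7-bis(methoxymethoxy)-2,2,6-trimethyl-3,4-dihydro-2H-chromen-8-yl]-3-phenylpropan-1-one | Cc1c(OCOC)c2c(c(C(=O)CCc3ccccc3)c1OCOC)OC(C)(C)[C@@H](O)C2 | intermediate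
25 | 1-[(3S)-3,5,7-trihydroxy-2,2,6-trimethyl-3,4-dihydro-2H-chromen-8-yl]-3-phenylpropan-1-one | Cc1c(O)c2c(c(C(=O)CCc3ccccc3)c1O)OC(C)(C)[C@@H](O)C2 | target

**Totals**

Total step count: 11. Longest linear sequence: 11 steps (1 to 25; the route is linear, all other inputs are bought).

**Steps most likely to fail**

Step 8 (proposed method). The ring closure may be outrun by two-electron acyl transfer from the active ester to the aldehyde enolate, by hydrogen transfer inside the radical pair, or by intermolecular coupling. The fallback closes the same C2–C3 bond from 17 by a polar organochromium route, a reaction type established intermolecularly for alkyl N-acyloxyphthalimides and aldehydes. Treatment of 17 with CrCl2 (divalent chromium chloride, excess) in THF/DMF at 25 °C should reduce the active ester; the tertiary radical formed on loss of CO2 is captured by divalent chromium and the alkylchromium species adds to the aldehyde in a decarboxylative Nozaki–Hiyama–Kishi-type cyclisation. Aqueous work-up should give racemic 5,7-bis(methoxymethoxy)-2,2,6-trimethyl-3,4-dihydro-2H-chromen-3-ol F1. Oxidation of F1 with Dess–Martin periodinane (NaHCO3, CH2Cl2, 0 °C) returns to the route at ketone 19.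

Step 7. The active ester may hydrolyse in the aqueous buffer, and the enol of the newly formed arylacetaldehyde may be cleaved further by the osmium/periodate couple with loss of one more carbon. The fallback changes the order and stages the cleavage, setting out from acid 12. Dihydroxylation (K2OsO4·2H2O cat., N-methylmorpholine N-oxide, acetone/H2O) should give the diol acid 2-[2-(2,3-dihydroxypropyl)-3,5-bis(methoxymethoxy)-4-methylphenoxy]-2-methylpropanoic acid F2. The isolated diol is cleaved in the absence of osmium (NaIO4 on silica gel, CH2Cl2) to the aldehyde acid 2-[3,5-bis(methoxymethoxy)-4-methyl-2-(2-oxoethyl)phenoxy]-2-methylpropanoic acid F3. F3 is then esterified with N-hydroxyphthalimide 13 (N,N'-diisopropylcarbodiimide, DMAP, CH2Cl2) under anhydrous conditions, which rejoins the route at 17.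

Step 10. Ring metalation may be incomplete, or deprotonation may stray to the C6 methyl group (flanked by two MOM ethers) or to C4 once the C3 alkoxide is present. The fallback fixes the position by halogen instead of by deprotonation, setting out from 20. Bromination at C8, the only ring C–H, with N-bromosuccinimide (MeCN, −20 °C) should give (3S)-8-bromo-5,7-bis(methoxymethoxy)-2,2,6-trimethyl-3,4-dihydro-2H-chromen-3-ol F4. After alkoxide formation with MeLi (1.05 equiv, THF, −78 °C), bromine–lithium exchange with n-BuLi (1.1 equiv) gives the same dilithio species 22, which is acylated with 21 as in step 10; the route is rejoined at 24.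

**Further compounds**

F1 | step 8 | rac-5,7-bis(methoxymethoxy)-2,2,6-trimethyl-3,4-dihydro-2H-chromen-3-ol | Cc1c(OCOC)c2c(cc1OCOC)OC(C)(C)C(O)C2
F2 | step 7 | 2-[2-(2,3-dihydroxypropyl)-3,5-bis(methoxymethoxy)-4-methylphenoxy]-2-methylpropanoic acid (racemic) | Cc1c(OCOC)cc(OC(C)(C)C(=O)O)c(CC(O)CO)c1OCOC
F3 | step 7 | 2-[3,5-bis(methoxymethoxy)-4-methyl-2-(2-oxoethyl)phenoxy]-2-methylpropanoic acid | Cc1c(OCOC)cc(OC(C)(C)C(=O)O)c(CC=O)c1OCOC
F4 | step 10 | (3S)-8-bromo-5,7-bis(methoxymethoxy)-2,2,6-trimethyl-3,4-dihydro-2H-chromen-3-ol | Cc1c(OCOC)c2c(c(Br)c1OCOC)OC(C)(C)[C@@H](O)C2
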